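The catalyst charged as L is passed around: at each moment L, G, J.G and Q together make up that charge, and free J, J.G and Z together make up the J charged.

    G → Q (k1 = 0.00480 s⁻¹, Ea1 = 228 kJ mol⁻¹)
    J + G ⇌ J.G (K2 = 694 L mol⁻¹, k2 = 1.62 × 10⁹ L mol⁻¹ s⁻¹, Ea2 = 10.0 kJ mol⁻¹, ΔH2 = −12.0 kJ mol⁻¹)
    J.G ⇌ G + Z (K3 = 0.042 M, k3 = 16300 s⁻¹, Ea3 = 54.0 kJ mol⁻¹, ΔH3 = −20.0 kJ mol⁻¹)
    L → G (k4 = 0.337 s⁻¹, Ea4 = 74.0 kJ mol⁻¹)
    (constants at 37 °C)

common to all: J 2.0 mM; L 0.0021 mol%; time 3.0 s

| charge | temperature | remark |
|---|---|---|
| Saturday's | 52 °C |  |
| Monday's | 22 °C |  |
| Tuesday's | 37 °C |  |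
| Sunday's |  | at 22 °C until 1.5 s, from then on at 52 °C |

- constants are those at 37 °C; use the activation energies and enthalpies for any other temperature

- the flask with the highest amount of Z, in percent of the J charged ("all alike" if they lie within 1.5 percentage points) (Saturday's / Monday's / Tuesday's / Sunday's / all alike)
- final Z, as a percentage of the J charged, in Saturday's
- final Z, as a percentage of the J charged, in Monday's
- final Z, as a percentage of the J charged, in Tuesday's
- final Z, as a percentage of the J charged, in Sunday's

Minutes of the meeting. I went to the board first and said that the charge of L comes to 42.0 nM against 2.0 mM of J, so the catalyst takes a negligible part of the J, and the question is how fast so little of it can work.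

I took Tuesday's, which stands at 37 °C, where the constants need no conversion. There J.G falls back to J and G at 2.33 × 10⁶ s⁻¹, but goes on to Z at only 16300 s⁻¹, so I treated the forward leak as a small correction and let J, G and J.G stand in rapid pre-equilibrium.

I therefore proposed to carry one number, the holding ratio b, with the value 1.39 at full J in Tuesday's: the amount of J.G per G, reckoned as the equilibrium constant of the second step times the concentration of free J.

I then wrote the working share in J.G as b over one plus b, which is 58.1%. If every L were already G, Tuesday's would therefore make Z at 0.199 s⁻¹ of the J charged.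

But in Tuesday's L wakes gradually, with rate constant k = 0.337 s⁻¹, and by 3.0 s a share of 63.6% has woken by this reckoning. The time τ of full working is the elapsed time less that share divided by k, which is 1.11 s.

The loss to Q I set aside for Tuesday's, its constant being 0.00480 s⁻¹. My figure for Tuesday's was thus 22.1%, reckoned with J kept at full charge. I took the other temperatures no further by hand.

A colleague who had seen only the problem then read the forecast: Saturday's highest, with 63.5% in Saturday's, 2.5% in Monday's, 20.8% in Tuesday's and 35% in Sunday's. The colleague argued that “Heat speeds both activation and turnover” more than the loss costs. For Tuesday's the forecast stood below my figure.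

The simulation gives 64.7% in Saturday's, 2.44% in Monday's, 20.9% in Tuesday's and 35.3% in Sunday's, so Saturday's holds the most Z, as the forecast said. At 3.00 s Tuesday's has J at 79.1%, which scales b to 1.10, and the flask holds J.G at 33.1% and G at 30.3%, a ratio of 1.09. Monday's, with 879 L mol⁻¹ as its equilibrium constant and J at 97.6%, gives a holding ratio of 1.72, and that flask holds J.G at 13.2% and G at 7.74%, a ratio of 1.71.

The numbers come from no measurement.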